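**Plan**
Ring A is the acyl ring: C1 bears the depside carbonyl, then C2 OH, C3 CH3, C4 OH, C5 Cl, C6 CH3. The retrosynthesis cuts it at C1–C2 and C5–C6.
The enabling feature is that C1 lies between oxygenated C2 and methyl-bearing C6, and C6 adjoins C5–Cl. C1/C6 therefore map onto a but-2-ynoate, and C2–C5 onto a 4-chloro-2-methylbuta-1,3-diene with two oxygens on its C1 and one on its C3.
The depside C–O bond is cut next, at the level of unhindered but-2-ynoic acid. Ring B (methyl orsellinate) is bought intact and carries the alkyne.
Forward: O4-acylation and O2-silylation of ring B (steps 1–2); crossed Claisen and two-stage silylation to the chlorodiene (steps 3–5); Diels–Alder/aromatisation builds ring A on the ester already in place (step 6); desilylation (step 7).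
Stereochemistry: the target has no stereocentre and no stereogenic double bond. The diene geometry and the two transient stereocentres of the cycloadduct are erased on aromatisation.

Key step: step 6

Remark: enolates, enol ethers and the diene are each drawn as one double-bond isomer, and 8, 9 and 13 are racemic; none of this matters, because all these elements are gone after step 6.

**Step 1**
Reactants: 1 methyl orsellinate (methyl 2,4-dihydroxy-6-methylbenzoate); 2 but-2-ynoic acid
Product: 3 methyl 4-(but-2-ynoyloxy)-2-hydroxy-6-methylbenzoate
Conditions: N,N'-dicyclohexylcarbodiimide (DCC, 1.05 equiv), 4-(dimethylamino)pyridine (DMAP, 5 mol %), CH2Cl2, 0 °C to rt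
Reagents that add atoms: none
Why: Steglich esterification, the routine way to aryl but-2-ynoates, should acylate only O4 because the C2 hydroxyl is hydrogen-bonded to the neighbouring ester carbonyl and far less nucleophilic, while low DMAP loading at 0 °C limits base-induced isomerisation of the ynoate.

**Step 2**
Reactants: 3 methyl 4-(but-2-ynoyloxy)-2-hydroxy-6-methylbenzoate
Product: 4 methyl 4-(but-2-ynoyloxy)-2-(tert-butyldimethylsilyloxy)-6-methylbenzoate
Conditions: tBuMe2SiOTf (TBSOTf, 1.2 equiv), 2,6-lutidine (1.5 equiv), CH2Cl2, 0 °C
Reagents that add atoms: tert-butyldimethylsilyl triflate, CC(C)(C)[Si](C)(C)OS(=O)(=O)C(F)(F)F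
Why: O-silylation of a chelated phenol with a silyl triflate and a hindered pyridine base is standard; 2,6-lutidine neither adds to the ynoate nor cleaves the aryl ester, and the TBS ether (stable to chromatography and to 120 °C) removes the only proton that would destroy the ketene-acetal diene in step 6.

**Step 3**
Reactants: 5 methyl propanoate; 6 2-chloro-N-methoxy-N-methylacetamide
Product: 9 methyl 4-chloro-2-methyl-3-oxobutanoate (racemic), via lithium enolate of methyl propanoate 7 (not isolated), via chelated tetrahedral adduct 8 (not isolated)
Conditions: 5 (2.2 equiv), LiN(iPr)2 (LDA, commercial solution, 2.1 equiv), THF, −78 °C; then 6 (1 equiv), −78 °C; poured into cold 1 M HCl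
Reagents that add atoms: none
Why: Crossed Claisen-type acylation of a lithium ester enolate by an N-methoxy-N-methylamide (Weinreb ketone synthesis) keeps the carbonyl masked as chelate 8 until the acidic quench, so the chloroketone appears only when no base is left, which should suppress double addition, enolate exchange and Darzens-type closure onto the C–Cl bond; the labile C2 stereocentre is racemic and is erased in step 4.

**Step 4**
Reactants: 9 methyl 4-chloro-2-methyl-3-oxobutanoate
Product: 10 methyl (Z)-4-chloro-2-methyl-3-(trimethylsilyloxy)but-2-enoate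
Conditions: Me3SiCl (1.5 equiv), Et3N (1.5 equiv), toluene, rt, 2–3 d; filtration under Ar, concentration
Reagents that add atoms: chlorotrimethylsilane, C[Si](C)(C)Cl
Why: Soft enolisation and O-silylation of a β-keto ester is the first stage of the standard two-stage route to 1,3-bis(silyloxy)dienes and is known for both 2-alkyl and 4-chloro acetoacetates; charging the chlorosilane before the amine lets silylation outrun quaternisation of Et3N by the chloroketone.

**Step 5**
Reactants: 10 methyl (Z)-4-chloro-2-methyl-3-(trimethylsilyloxy)but-2-enoate
Product: 12 (1Z,3Z)-4-chloro-1-methoxy-2-methyl-1,3-bis(trimethylsilyloxy)buta-1,3-diene, via lithium dienolate 11 (not isolated)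
Conditions: LiN(iPr)2 (1.15 equiv), THF, −78 °C; Me3SiCl (1.3 equiv), −78 °C to rt; pentane, filtration under Ar, used crude
Reagents that add atoms: chlorotrimethylsilane, C[Si](C)(C)Cl
Why: Kinetic γ-deprotonation of the β-silyloxy enoate at the chlorine-acidified CH2 (the α-methyl group is not vinylogously activated) gives a delocalised dienolate that Me3SiCl traps on the ester oxygen, the standard second stage of bis(silyloxy)diene synthesis; chlorine is expected cis to the C3 silyloxy group, which is the outside position of the s-cis diene.

**Step 6**
Reactants: 4 methyl 4-(but-2-ynoyloxy)-2-(tert-butyldimethylsilyloxy)-6-methylbenzoate; 12 (1Z,3Z)-4-chloro-1-methoxy-2-methyl-1,3-bis(trimethylsilyloxy)buta-1,3-diene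
Product: 14 methyl 2-(tert-butyldimethylsilyloxy)-4-[5-chloro-3,6-dimethyl-2,4-bis(trimethylsilyloxy)benzoyloxy]-6-methylbenzoate, via cyclohexa-1,4-diene cycloadduct 13 (not isolated)
Conditions: 12 (2.5 equiv), neat (or 2 M in toluene), sealed tube, Ar, 120 °C, 24–48 h; volatiles removed at 0.1 mbar, crude 14 carried on
Reagents that add atoms: none
Why: Proposed new method: diene 12, whose HOMO is raised by three oxygen donors and is largest at the chlorine-bearing terminus, should bond through that carbon to the electrophilic β-carbon of ynoate 4 (C5–C6) while the ketene-acetal carbon closes onto the α-carbon (C1–C2), a concerted but strongly asynchronous normal-demand intermolecular [4+2] cycloaddition that closes ring A as a six-membered carbocycle, cyclohexa-1,4-diene 13. In 13 the acetal carbon C2 carries only nucleofuges (OMe, OSiMe3) and C5 carries the single ring hydrogen, so the arene can only arise by departure of the more basic methoxy group and loss of the C5 proton, a net 1,4-elimination of methanol that retains both the chlorine and the C2 oxygen. The closest known reaction type is the thermal Diels–Alder/aromatisation of 1-alkoxy-1,3-bis(silyloxy)buta-1,3-dienes with β-alkyl acetylenic esters to 6-alkylresorcylates; not yet shown is a diene substituted at C2 and chlorinated at its bonding terminus meeting a β-methyl ynoate to give a hexasubstituted benzene. The one selectivity needed is regiochemical and is secured by the matched polarisation of the two partners, with the (3Z) geometry holding chlorine on the outside of the s-cis diene, away from the incoming alkyne. Reactivity is helped by the aryl ester, which lowers the alkyne LUMO more than an alkyl ester would, by the high concentration, and by excess 12, which also scavenges the methanol released before it can desilylate 14. The two stereocentres of 13 (C2 and C5) are transient and disappear on aromatisation, so no stereocontrol is required.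

**Step 7**
Reactants: 14 methyl 2-(tert-butyldimethylsilyloxy)-4-[5-chloro-3,6-dimethyl-2,4-bis(trimethylsilyloxy)benzoyloxy]-6-methylbenzoate
Product: 15 methyl 4-(5-chloro-2,4-dihydroxy-3,6-dimethylbenzoyloxy)-2-hydroxy-6-methylbenzoate (target)
Conditions: Bu4NF (3.3 equiv), AcOH (3.5 equiv), THF, 0 °C to rt
Reagents that add atoms: none
Why: Fluoride-induced cleavage of aryl silyl ethers is fast at 0 °C, and the acetic acid buffer keeps the liberated phenoxides protonated, so the methyl ester, the aryl chloride and the depside ester (its carbonyl shielded by two ortho substituents) should stay untouched.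

**Compound list**
1 | methyl orsellinate (methyl 2,4-dihydroxy-6-methylbenzoate) | COC(=O)c1c(C)cc(O)cc1O | starting material
2 | but-2-ynoic acid | CC#CC(=O)O | starting material
3 | methyl 4-(but-2-ynoyloxy)-2-hydroxy-6-methylbenzoate | COC(=O)c1c(C)cc(OC(=O)C#CC)cc1O | intermediate
4 | methyl 4-(but-2-ynoyloxy)-2-(tert-butyldimethylsilyloxy)-6-methylbenzoate | COC(=O)c1c(C)cc(OC(=O)C#CC)cc1O[Si](C)(C)C(C)(C)C | intermediate
5 | methyl propanoate | CCC(=O)OC | starting material
6 | 2-chloro-N-methoxy-N-methylacetamide | CON(C)C(=O)CCl | starting material
7 | lithium enolate of methyl propanoate (not isolated; methyl trans to OLi) | C/C=C(/[O-])OC.[Li+] | intermediate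
8 | chelated tetrahedral adduct, lithium 1-chloro-2-[methoxy(methyl)amino]-4-methoxy-3-methyl-4-oxobutan-2-olate (not isolated; racemic diastereomer mixture) | COC(=O)C(C)C([O-])(CCl)N(C)OC.[Li+] | intermediate
9 | methyl 4-chloro-2-methyl-3-oxobutanoate (racemic, labile stereocentre) | COC(=O)C(C)C(=O)CCl | intermediate
10 | methyl (Z)-4-chloro-2-methyl-3-(trimethylsilyloxy)but-2-enoate | COC(=O)/C(C)=C(/CCl)O[Si](C)(C)C | intermediate
11 | lithium dienolate of 10 (not isolated) | CO/C([O-])=C(C)/C(O[Si](C)(C)C)=C/Cl.[Li+] | intermediate
12 | (1Z,3Z)-4-chloro-1-methoxy-2-methyl-1,3-bis(trimethylsilyloxy)buta-1,3-diene | CO/C(O[Si](C)(C)C)=C(C)/C(O[Si](C)(C)C)=C/Cl | intermediate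
13 | cyclohexa-1,4-diene cycloadduct (not isolated; racemic, one enantiomer drawn): ring A with C1=C6 and C3=C4, C2 bearing OMe and OSiMe3, C5 bearing H and Cl, OMe and Cl cis | CO[C@@]1(O[Si](C)(C)C)C(C)=C(O[Si](C)(C)C)[C@@H](Cl)C(C)=C1C(=O)Oc2cc(C)c(C(=O)OC)c(O[Si](C)(C)C(C)(C)C)c2 | intermediate
14 | methyl 2-(tert-butyldimethylsilyloxy)-4-[5-chloro-3,6-dimethyl-2,4-bis(trimethylsilyloxy)benzoyloxy]-6-methylbenzoate | COC(=O)c1c(C)cc(OC(=O)c2c(C)c(Cl)c(O[Si](C)(C)C)c(C)c2O[Si](C)(C)C)cc1O[Si](C)(C)C(C)(C)C | intermediate
15 | methyl 4-(5-chloro-2,4-dihydroxy-3,6-dimethylbenzoyloxy)-2-hydroxy-6-methylbenzoate (CNP0171762.0) | COC(=O)c1c(C)cc(OC(=O)c2c(C)c(Cl)c(O)c(C)c2O)cc1O | target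

**Step count**
Total steps: 7.
Longest linear sequence: 5 steps (5/6 → 9 → 10 → 12 → 14 → 15).

**Steps most likely to fail**

**Step 6.**
- Risk: bond formation between the chlorinated diene terminus and the methyl-bearing alkyne carbon may be too slow. Thermal silyl migration, protodesilylation of the diene or [2+2] addition of the ketene acetal could then outrun the cycloaddition.
- Fallback (known chemistry): this sets out from 1 and comes back at 15. Ring A is taken ready-made and the depside bond is formed by classical esterification.
- Commercial methyl 2,4-dihydroxy-3,6-dimethylbenzoate F1 is chlorinated at its only free ring position with SO2Cl2 (1 equiv, Et2O/CH2Cl2, 0 °C) to methyl 5-chloro-2,4-dihydroxy-3,6-dimethylbenzoate F2.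
- The hindered ester is cleaved in cold concentrated H2SO4, followed by ice, to give 5-chloro-2,4-dihydroxy-3,6-dimethylbenzoic acid F3.
- The acid is condensed with the unhindered C4 hydroxyl of 1 by DCC in toluene, the established depside coupling of free phenolic acids. Its own C4 hydroxyl is flanked by CH3 and Cl and should not compete. This gives 15 directly.

**Step 5.**
- Risk: after γ-lithiation the chlorine-bearing carbon may lose chloride in a carbenoid manner or alkylate a second molecule, and silylation may fall partly on carbon.
- Fallback: this sets out from 4 and comes back at 15. The diene carries no chlorine, and the halogen enters last by electrophilic substitution.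
- Commercial methyl 2-methyl-3-oxobutanoate F4 goes through the same two stages (Me3SiCl/Et3N, then LiN(iPr)2/Me3SiCl). It passes via methyl (Z)-2-methyl-3-(trimethylsilyloxy)but-2-enoate F5 to 1-methoxy-2-methyl-1,3-bis(trimethylsilyloxy)buta-1,3-diene F6, whose free terminus is less hindered and more nucleophilic.
- Heating it with 4 should give methyl 2-(tert-butyldimethylsilyloxy)-4-[3,6-dimethyl-2,4-bis(trimethylsilyloxy)benzoyloxy]-6-methylbenzoate F7.
- Bu4NF/AcOH then frees methyl 4-(2,4-dihydroxy-3,6-dimethylbenzoyloxy)-2-hydroxy-6-methylbenzoate F8.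
- One equivalent of SO2Cl2 (Et2O/CH2Cl2, 0 °C) should chlorinate C5 of ring A to give 15. This is the only position ortho to one free hydroxyl and para to another.

**Step 3.**
- Risk: proton transfer from the acidic ClCH2 group of the amide to the enolate, or early collapse of the tetrahedral adduct followed by attack of remaining enolate on the chloroketone.
- Fallback: this sets out from 5 and comes back at 9. The basic enolate is replaced by a neutral nucleophile.
- Compound 5 is converted with LiN(iPr)2/Me3SiCl (THF, −78 °C) into (E)-1-methoxy-1-(trimethylsilyloxy)prop-1-ene F9.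
- This is C-acylated by chloroacetyl chloride in CH2Cl2 with catalytic ZnCl2 (Mukaiyama-type acylation of a ketene silyl acetal). Aqueous work-up gives 9.

**Further compounds**
F1 | step 6 | methyl 2,4-dihydroxy-3,6-dimethylbenzoate (commercial) | COC(=O)c1c(C)cc(O)c(C)c1O
F2 | step 6 | methyl 5-chloro-2,4-dihydroxy-3,6-dimethylbenzoate | COC(=O)c1c(C)c(Cl)c(O)c(C)c1O
F3 | step 6 | 5-chloro-2,4-dihydroxy-3,6-dimethylbenzoic acid | OC(=O)c1c(C)c(Cl)c(O)c(C)c1O
F4 | step 5 | methyl 2-methyl-3-oxobutanoate (commercial, racemic) | COC(=O)C(C)C(C)=O
F5 | step 5 | methyl (Z)-2-methyl-3-(trimethylsilyloxy)but-2-enoate | COC(=O)/C(C)=C(/C)O[Si](C)(C)C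
F6 | step 5 | 1-methoxy-2-methyl-1,3-bis(trimethylsilyloxy)buta-1,3-diene | CO/C(O[Si](C)(C)C)=C(C)/C(=C)O[Si](C)(C)C
F7 | step 5 | methyl 2-(tert-butyldimethylsilyloxy)-4-[3,6-dimethyl-2,4-bis(trimethylsilyloxy)benzoyloxy]-6-methylbenzoate | COC(=O)c1c(C)cc(OC(=O)c2c(C)cc(O[Si](C)(C)C)c(C)c2O[Si](C)(C)C)cc1O[Si](C)(C)C(C)(C)C
F8 | step 5 | methyl 4-(2,4-dihydroxy-3,6-dimethylbenzoyloxy)-2-hydroxy-6-methylbenzoate | COC(=O)c1c(C)cc(OC(=O)c2c(C)cc(O)c(C)c2O)cc1O
F9 | step 3 | (E)-1-methoxy-1-(trimethylsilyloxy)prop-1-ene | C/C=C(/O[Si](C)(C)C)OC
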